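A direct plan would brominate 4-methoxy-3-methylphenol A1 to bromophenol A2, add dilithiated A2 to oxetan-3-one A3 to give oxetanol A4, angeloylate its phenol to give aryl angelate A5, open the oxetane with tigloyl bromide A6 under a chiral squaramide to give bromohydrin A7 and close the epoxide with carbonate.
The enantioselective acyl bromide opening would be weakest: no precedent with acyl halides, an uncatalysed HBr background and a Z-angelate exposed to HBr.
The aryllithium addition would risk enolising the oxetanone.
The carbonate closure could shift the angeloyl group from the phenol oxygen to the tertiary alkoxide.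

**Strategy.** The benzene ring is not bought; it is built last, around the finished oxirane. With the ring numbered C1 (O-angelate), C2 (oxiranyl), C4 (OMe) and C5 (Me), a Dötz benzannulation joins alkyne 8 (C2, C3 and the complete chiral side chain), the isopropenyl(methoxy)carbene ligand of 14 (C4, C5, C6) and one CO ligand (C1 and its oxygen); acylation in the same flask adds the angelate. One operation thus forms three ring C–C bonds and the aryl ester and fixes the 1,2,4,5-pattern through the regiochemistry of a terminal alkyne. The stereocentre is set beforehand by Sharpless epoxidation of a small enynol, so no oxetane opening, aryllithium addition or halohydrin closure is needed.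

Key step: step 5

Assumption: with L-(+)-diisopropyl tartrate, enynol 3 is taken to be epoxidised in the same facial sense as 2-methylprop-2-en-1-ol, which gives the (S)-2-substituted glycidol; the alkynyl group, like methyl, ranks lowest, so the descriptor is also (S).

**Step 1**
Reactants: 1 2-bromoprop-2-en-1-ol; 2 ethynyltrimethylsilane
Product: 3 2-methylidene-4-(trimethylsilyl)but-3-yn-1-ol
Conditions: Pd(PPh3)2Cl2 (2 mol %), CuI (4 mol %), iPr2NH (3 equiv), THF, 23 °C, 12 h
Reagents that add atoms: ethynyltrimethylsilane (2), C#C[Si](C)(C)C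
Why: Sonogashira coupling, in which zerovalent palladium inserts into the vinyl C–Br bond, the alkynylcopper species formed with CuI transmetalates and reductive elimination joins the alkyne to C2 of the allyl unit, tolerates the free primary alcohol.

**Step 2**
Reactants: 3 2-methylidene-4-(trimethylsilyl)but-3-yn-1-ol; 4 cumene hydroperoxide; 5 tigloyl chloride, (2E)-2-methylbut-2-enoyl chloride
Product: 7 [(2R)-2-[(trimethylsilyl)ethynyl]oxiran-2-yl]methyl (2E)-2-methylbut-2-enoate, via epoxy alcohol 6 (not isolated)
Conditions: Ti(OiPr)4 (10 mol %), L-(+)-diisopropyl tartrate (12 mol %), 4 (2.0 equiv), 4 Å molecular sieves, CH2Cl2, −20 °C, 24 h; P(OMe)3 (1.0 equiv), −20 °C; then pyridine (4 equiv), DMAP (5 mol %), 5 (2.0 equiv), −20 to 0 °C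
Reagents that add atoms: cumene hydroperoxide (4), CC(C)(OO)c1ccccc1; tigloyl chloride (5), C/C=C(\C)C(=O)Cl
Why: Katsuki–Sharpless asymmetric epoxidation, in which the allylic alkoxide and the hydroperoxide are bound to titanium in the catalyst formed from Ti(OiPr)4 and the tartrate and the L-(+)-tartrate exposes the alkene face that leads to the (S)-epoxy alcohol 6, sets the quaternary oxirane carbon, and the known in-flask acylation of the crude epoxy alcohol (pyridine instead of Et3N, so that no vinylketene deconjugates the tiglate) should give the stable ester 7, whose descriptor is (R) only because the ester arm gains CIP rank.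

**Step 3**
Reactants: 7 [(2R)-2-[(trimethylsilyl)ethynyl]oxiran-2-yl]methyl (2E)-2-methylbut-2-enoate
Product: 8 [(2R)-2-ethynyloxiran-2-yl]methyl (2E)-2-methylbut-2-enoate
Conditions: TBAF (1.1 equiv), AcOH (1.2 equiv), THF, 0 °C, 30 min
Reagents that add atoms: none
Why: Fluoride attacks silicon and acetic acid protonates the alkynyl anion (protodesilylation), while the buffered medium should leave the tiglate, the oxirane and with them the stereocentre untouched.

**Step 4**
Reactants: 9 2-bromoprop-1-ene; 10 hexacarbonylchromium, Cr(CO)6; 11 trimethyloxonium tetrafluoroborate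
Product: 14 pentacarbonyl[methoxy(prop-1-en-2-yl)methylidene]chromium, via prop-1-en-2-yllithium 12 (not isolated), via lithium acyl chromate 13 (not isolated)
Conditions: t-BuLi (2.0 equiv), Et2O, −78 °C; 10 (1.0 equiv), −78 to 23 °C; then 11 (1.3 equiv), CH2Cl2/H2O, 0 °C
Reagents that add atoms: hexacarbonylchromium (10), O=C=[Cr](=C=O)(=C=O)(=C=O)(=C=O)=C=O; trimethyloxonium tetrafluoroborate (11), C[O+](C)C.F[B-](F)(F)F
Why: Fischer carbene synthesis, in which bromine–lithium exchange gives vinyllithium 12, this adds to a CO ligand of Cr(CO)6 to give acyl chromate 13, and the hard oxonium salt methylates the acyl oxygen.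

**Step 5**
Reactants: 8 [(2R)-2-ethynyloxiran-2-yl]methyl (2E)-2-methylbut-2-enoate; 14 pentacarbonyl[methoxy(prop-1-en-2-yl)methylidene]chromium; 15 angelic anhydride, (2Z)-2-methylbut-2-enoic anhydride
Product: 18 [(2R)-2-{5-methoxy-4-methyl-2-[(2Z)-2-methylbut-2-enoyloxy]phenyl}oxiran-2-yl]methyl (2E)-2-methylbut-2-enoate, via tricarbonylchromium phenol complex 16 (not isolated), via tricarbonylchromium aryl angelate complex 17 (not isolated)
Conditions: 14 (1.5 equiv), THF (0.05 M), 50 °C, 12 h, argon; then 15 (2.0 equiv), iPr2NEt (3.0 equiv), 23 °C, 6 h; then air, diffuse daylight, Et2O, 23 °C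
Reagents that add atoms: pentacarbonyl[methoxy(prop-1-en-2-yl)methylidene]chromium (14), COC(C(C)=C)=[Cr](=C=O)(=C=O)(=C=O)(=C=O)=C=O; angelic anhydride (15), C/C=C(/C)C(=O)OC(=O)/C(C)=C\C
Why: Thermal loss of one CO from 14 lets the terminal alkyne of 8 insert so that its CH carbon bonds to the carbene carbon (C3–C4) and the carbon bearing the oxiranyl group becomes the new carbene carbon; CO insertion (C1–C2) gives a chromium-bound dienylketene, whose 6π-electrocyclic closure onto the isopropenyl CH2 (C1–C6) and tautomerisation should deliver the phenol as its Cr(CO)3 complex 16. The closest known reaction type is the Dötz benzannulation of alkenyl(methoxy)carbene chromium complexes with terminal alkynes, run with acylation of the metal-bound phenol in the same flask. The only ring closed is the benzene ring, in a formal [3+2+1] mode completed by the electrocyclisation. No stereocentre is created: none of the four bonds of oxirane C2 takes part, so the (R) centre of 8 is carried over, and the planar chirality of 16 and 17 vanishes when air removes the metal. The step needs regiocontrol (oxiranyl carbon next to the CO-derived C1), secured by the steric difference between H and a fully substituted carbon on the alkyne, and phenol formation over cyclopentannulation, secured by the alkenyl methoxy complex in THF. Capping the phenol with angelic anhydride and a non-nucleophilic amine before demetalation should keep the Z geometry and avoids handling a free ortho-hydroxyphenyl oxirane, which could ionise at the benzylic C–O bond.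

**Compound list**
1 | 2-bromoprop-2-en-1-ol | C=C(Br)CO | starting material
2 | ethynyltrimethylsilane | C#C[Si](C)(C)C | starting material
3 | 2-methylidene-4-(trimethylsilyl)but-3-yn-1-ol | C=C(CO)C#C[Si](C)(C)C | intermediate
4 | cumene hydroperoxide | CC(C)(OO)c1ccccc1 | starting material
5 | tigloyl chloride, (2E)-2-methylbut-2-enoyl chloride | C/C=C(\C)C(=O)Cl | starting material
6 | [(2S)-2-[(trimethylsilyl)ethynyl]oxiran-2-yl]methanol | C[Si](C)(C)C#C[C@]1(CO)CO1 | intermediate
7 | [(2R)-2-[(trimethylsilyl)ethynyl]oxiran-2-yl]methyl (2E)-2-methylbut-2-enoate | C[Si](C)(C)C#C[C@]1(COC(=O)/C(C)=C/C)CO1 | intermediate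
8 | [(2R)-2-ethynyloxiran-2-yl]methyl (2E)-2-methylbut-2-enoate | C#C[C@]1(COC(=O)/C(C)=C/C)CO1 | intermediate
9 | 2-bromoprop-1-ene | C=C(C)Br | starting material
10 | hexacarbonylchromium, Cr(CO)6 | O=C=[Cr](=C=O)(=C=O)(=C=O)(=C=O)=C=O | starting material
11 | trimethyloxonium tetrafluoroborate | C[O+](C)C.F[B-](F)(F)F | starting material
12 | prop-1-en-2-yllithium | [Li]C(C)=C | intermediate
13 | lithium pentacarbonyl(2-methylprop-2-enoyl)chromate | [Li+].C=C(C)C(=O)[Cr-](=C=O)(=C=O)(=C=O)(=C=O)=C=O | intermediate
14 | pentacarbonyl[methoxy(prop-1-en-2-yl)methylidene]chromium | COC(C(C)=C)=[Cr](=C=O)(=C=O)(=C=O)(=C=O)=C=O | intermediate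
15 | angelic anhydride, (2Z)-2-methylbut-2-enoic anhydride | C/C=C(/C)C(=O)OC(=O)/C(C)=C\C | starting material
16 | tricarbonyl(η6-arene)chromium complex of [(2R)-2-(2-hydroxy-5-methoxy-4-methylphenyl)oxiran-2-yl]methyl (2E)-2-methylbut-2-enoate, both faces (arene and Cr(CO)3 written as two parts) | Oc1cc(C)c(OC)cc1[C@]1(COC(=O)/C(C)=C/C)CO1.O=C=[Cr](=C=O)=C=O | intermediate
17 | tricarbonyl(η6-arene)chromium complex of 18, both faces (arene and Cr(CO)3 written as two parts) | C/C=C(/C)C(=O)Oc1cc(C)c(OC)cc1[C@]1(COC(=O)/C(C)=C/C)CO1.O=C=[Cr](=C=O)=C=O | intermediate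
18 | [(2R)-2-{5-methoxy-4-methyl-2-[(2Z)-2-methylbut-2-enoyloxy]phenyl}oxiran-2-yl]methyl (2E)-2-methylbut-2-enoate | C/C=C(/C)C(=O)Oc1cc(C)c(OC)cc1[C@]1(COC(=O)/C(C)=C/C)CO1 | target

Total step count: 5. Longest linear sequence: 4 (steps 1, 2, 3 and 5); step 4 is a one-step side branch.

**Steps most likely to fail**

Step 5. The propargylic oxirane may not survive the chromium vinylcarbene and ketene stages (ring opening or rearrangement), the bulky alkyne may divert to cyclobutenone or two-alkyne products, and the Z ester may partly isomerise during acylation. The fallback masks the oxirane and closes it after the arene exists. It sets out from 8: LiCl and AcOH in THF at 23 °C would open the oxirane at its CH2 to give (2S)-2-(chloromethyl)-2-hydroxybut-3-yn-1-yl (2E)-2-methylbut-2-enoate F1. Benzannulation with 14 and acylation with 15 as in step 5 would lead, through the tricarbonylchromium complex of the chlorohydrin phenol F2 and the tricarbonylchromium complex of its angelate F3, to (2S)-3-chloro-2-hydroxy-2-{5-methoxy-4-methyl-2-[(2Z)-2-methylbut-2-enoyloxy]phenyl}propyl (2E)-2-methylbut-2-enoate F4 after air demetalation; the tertiary alcohol should not be acylated without DMAP. Cs2CO3 in MeCN at 0 °C would then close the oxirane by 3-exo-tet displacement with the arrangement at carbon kept, and the fallback comes back to the route at 18.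

Step 2. Oxygen transfer to the alkyne-conjugated 1,1-disubstituted alkene may be slow and the facial selectivity eroded, and the titanium alkoxide may open the product. The fallback replaces catalytic enantioselection by resolution. It sets out from 3: VO(acac)2 (2 mol %) and t-BuOOH in CH2Cl2 at 0 °C would give racemic {2-[(trimethylsilyl)ethynyl]oxiran-2-yl}methanol F5. A lipase from Burkholderia cepacia with vinyl acetate in t-BuOMe at 30 °C, stopped a little beyond half conversion, would acetylate the (R)-alcohol to [(2S)-2-[(trimethylsilyl)ethynyl]oxiran-2-yl]methyl acetate F6 and leave the (S)-alcohol; the sense of the enzyme would have to be secured by a screen. The fallback comes back to the route at 6, which is esterified with 5 (pyridine, DMAP, CH2Cl2, 0 °C) to give 7.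

Step 3. Fluoride or acetate may open the oxirane or cleave the tiglate before the silyl group is gone. The fallback removes silicon before the oxirane and the ester exist. It sets out from 3: K2CO3 in MeOH at 0 °C would give 2-methylidenebut-3-yn-1-ol F7, kept in CH2Cl2 solution because it is volatile. Epoxidation and in-flask tigloylation under the conditions of step 2 would pass through [(2S)-2-ethynyloxiran-2-yl]methanol F8, and the fallback comes back to the route at 8.

**Further compounds**
F1 | step 5 | (2S)-2-(chloromethyl)-2-hydroxybut-3-yn-1-yl (2E)-2-methylbut-2-enoate | C#C[C@](O)(COC(=O)/C(C)=C/C)CCl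
F2 | step 5 | tricarbonyl(η6-arene)chromium complex of (2S)-3-chloro-2-hydroxy-2-(2-hydroxy-5-methoxy-4-methylphenyl)propyl (2E)-2-methylbut-2-enoate | Oc1cc(C)c(OC)cc1[C@](O)(COC(=O)/C(C)=C/C)CCl.O=C=[Cr](=C=O)=C=O
F3 | step 5 | tricarbonyl(η6-arene)chromium complex of F4 | C/C=C(/C)C(=O)Oc1cc(C)c(OC)cc1[C@](O)(COC(=O)/C(C)=C/C)CCl.O=C=[Cr](=C=O)=C=O
F4 | step 5 | (2S)-3-chloro-2-hydroxy-2-{5-methoxy-4-methyl-2-[(2Z)-2-methylbut-2-enoyloxy]phenyl}propyl (2E)-2-methylbut-2-enoate | C/C=C(/C)C(=O)Oc1cc(C)c(OC)cc1[C@](O)(COC(=O)/C(C)=C/C)CCl
F5 | step 2 | racemic {2-[(trimethylsilyl)ethynyl]oxiran-2-yl}methanol | C[Si](C)(C)C#CC1(CO)CO1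
F6 | step 2 | [(2S)-2-[(trimethylsilyl)ethynyl]oxiran-2-yl]methyl acetate | C[Si](C)(C)C#C[C@@]1(COC(C)=O)CO1
F7 | step 3 | 2-methylidenebut-3-yn-1-ol | C=C(CO)C#C
F8 | step 3 | [(2S)-2-ethynyloxiran-2-yl]methanol | C#C[C@]1(CO)CO1
A1 | direct plan | 4-methoxy-3-methylphenol | Oc1cc(C)c(OC)cc1
A2 | direct plan | 2-bromo-4-methoxy-5-methylphenol | Oc1cc(C)c(OC)cc1Br
A3 | direct plan | oxetan-3-one | O=C1COC1
A4 | direct plan | 3-(2-hydroxy-5-methoxy-4-methylphenyl)oxetan-3-ol | Oc1cc(C)c(OC)cc1C1(O)COC1
A5 | direct plan | 2-(3-hydroxyoxetan-3-yl)-4-methoxy-5-methylphenyl (2Z)-2-methylbut-2-enoate | C/C=C(/C)C(=O)Oc1cc(C)c(OC)cc1C1(O)COC1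
A6 | direct plan | tigloyl bromide, (2E)-2-methylbut-2-enoyl bromide | C/C=C(\C)C(=O)Br
A7 | direct plan | (2S)-3-bromo-2-hydroxy-2-{5-methoxy-4-methyl-2-[(2Z)-2-methylbut-2-enoyloxy]phenyl}propyl (2E)-2-methylbut-2-enoate | C/C=C(/C)C(=O)Oc1cc(C)c(OC)cc1[C@](O)(COC(=O)/C(C)=C/C)CBr
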